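The readings are simulated with constants of no real substance.

At 8.00 min, the last reading of the eta run, left-handed product stands at 23% and left-handed substrate at 27%, and with that reading in front of me I must decide whether the next flask gets more partner or more free catalyst.

| setting | eta | delta | zeta | flask |
|---|---|---|---|---|
| left-handed substrate | 0.20 mM | 0.20 mM | 0.40 mM | 0.20 mM |
| right-handed substrate | 0.20 mM | 0.20 mM | 0.40 mM | 0.20 mM |
| partner | 1 equiv | 4 equiv | 2 equiv | 2.00 equiv |
| protic impurity | 0.060 mM | 0.060 mM | 0.060 mM | 0.0600 mM |
| free catalyst | 0.05 mol% | 0.05 mol% | 0.05 mol% | 0.05 mol% |
| stray impurity | 0.012 µM | 0.012 µM | 0.012 µM | 0.012 µM |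
| remark | run made earlier | run made earlier | run made earlier |  |

| run | time / min | left-handed product / % | left-handed substrate / % |
|---|---|---|---|
| eta | 1.33 | 11 | 36 |
| eta | 2.50 | 14 | 35 |
| eta | 4.00 | 20 | 31 |
| eta | 5.00 | 20 | 30 |
| eta | 6.00 | 19 | 26 |
| eta | 8.00 | 23 | 27 |
| delta | 0.500 | 19 | 32 |
| delta | 1.33 | 33 | 16 |
| delta | 2.50 | 41 | 7 |
| delta | 4.00 | 46 | 6 |
| delta | 6.00 | 48 | 1 |
| delta | 8.00 | 49 | 1 |
| zeta | 1.33 | 38 | 12 |
| zeta | 3.00 | 46 | 5 |
| zeta | 4.00 | 43 | 5 |
| zeta | 6.00 | 49 | 3 |
| zeta | 8.00 | 42 | 2 |

(readings scatter by 2 percentage points)

- free catalyst is single-handed; left-handed substrate and right-handed substrate are mirror images of each other, charged as a racemate, each of them at the stated concentration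
- what was read earlier has a scatter of 2 percentage points, one standard deviation

- apparent order in free catalyst when 50% of the left-handed substrate and right-handed substrate together are converted (percent change of the rate of making left-handed product for one percent more free catalyst charged)
- apparent order in partner when 50% of the left-handed substrate and right-handed substrate together are converted (percent change of the rate of making left-handed product for one percent more partner charged)

If the protic impurity takes its own share of partner, the eta run has 0.140 mM of partner for 0.400 mM of both substrates together, so there partner is the limiting reagent. The first reading of the delta run, set against the first of the eta run, gives a rise in mean slope of 4.59 for 4.00 times the partner, a rough reading that carries the scatter of both and compares spans of different length, so I assume the rate proportional to [partner] and to [left-handed substrate], with one partner used for each substrate converted.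

At a fixed conversion of both substrates together, and if the split between them stays the same, [left-handed substrate] does not move with the partner charged, but [partner] does. In the flask it is the charge of 0.400 mM, less 0.200 mM taken by conversion at 50%, less 0.0600 mM taken by the protic impurity, which leaves 0.140 mM. One percent more charge adds one percent of the whole charge to this small remainder, so the apparent order in partner is the charge-to-remainder ratio, the partner charged over the partner left at that conversion, 2.86. I therefore keep the free catalyst at 0.05 mol% and raise the partner, which at that conversion buys more rate per percent than the forecast's catalyst order.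

The forecast gives 1.1 for free catalyst and 2.9 for partner, on the ground that "Rate is therefore first order in partner", and its partner figure is mine rounded.

The flask gives 2.9 for partner and 1.1 for free catalyst, and it reaches 50% conversion of both substrates together at 3.33 min.

    free catalyst + stray impurity → spent catalyst (k = 3.40 × 10⁷ M⁻¹ s⁻¹)
    partner + protic impurity → quenched reagent (k = 680 M⁻¹ s⁻¹)
    partner + free catalyst + right-handed substrate → free catalyst + right-handed product (k = 1.20 × 10⁸ M⁻² s⁻¹)
    partner + free catalyst + left-handed substrate → free catalyst + left-handed product (k = 2.70 × 10⁸ M⁻² s⁻¹)

At 3.00 min the flask holds protic impurity at 0% of its charge and quenched reagent at 0.0600 mM. The same subtraction at a converted fraction of 0.7 leaves 0.0600 mM of partner, so the charge-to-remainder ratio there is 6.67, [partner] is 0.429 of its value at 50%, and the rate of making left-handed product at 9.74 min is 0.19 of the rate at 50%.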